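## Retrosynthetic overview

1. Locants: oxane ring O1, C2 (bears the pyridone), C3 (methyl), C4, C5 (alkylidene), C6; side chain C1'–C8' counted from the ring. The last cut is at C2–C(pyridone) and C2–O1. It gives 1,4-dihydroxy-5-phenylpyridin-2(1H)-one and a 3-methyl-5-trienylidene-oxan-2-ol, joined by Knoevenagel condensation and ring-closing oxa-Michael addition, which sets C2.
2. The key cut is C1'–C2', made together with C4–C5. The masked open form of the lactol falls into an E,E-dienyl iodide, prop-2-yn-1-ol (C6, C5, C1') and a C4 Grignard reagent that carries C2 as a dioxolane. All three are united in one flask by copper-catalysed anti-carbomagnesiation followed by palladium-catalysed coupling.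
3. Enabling feature: in the oxane ring, O1 sits on C6, allylic to the exocyclic C5=C1' bond, and the triene chain is cis to C6. The array O1–C6–C5=C1' is therefore the open form of a five-membered 2,5-dihydro-1,2-oxamagnesole. This temporary ring fixes the Z geometry and delivers C1' as a nucleophile.
4. Both methyl-bearing stereocentres (C3 and C6') come from the same enantiomer of one commercial C4 unit, (S)-3-bromo-2-methylpropan-1-ol, read in opposite directions.
5. Ring order: the pyridine ring is bought and turned into the N-hydroxypyridone; then the temporary oxamagnesole ring forms; then the oxane ring forms, first as the lactol and finally re-closed on the pyridone methide.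

Key step: step 5

Remark on the chemistry: lactol 13 is taken as a mixture of C2 epimers and the alkylidene geometry of 19 is left open. Neither matters, because C2 is trigonal in 19 and is set only in the ring closure of step 11.

## Route

Step 1
Reactants: 1 (S)-3-bromo-2-methylpropan-1-ol
Product: 3 (S)-2-(1-bromopropan-2-yl)-1,3-dioxolane, via (S)-3-bromo-2-methylpropanal 2 (not isolated)
Conditions: Dess–Martin periodinane, CH2Cl2, 0 → 23 °C; short SiO2 plug; then (TMSOCH2)2, TMSOTf (5 mol %), CH2Cl2, −78 °C
Reagents that add atoms: 1,2-bis(trimethylsilyloxy)ethane, C[Si](C)(C)OCCO[Si](C)(C)C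
Why: Dess–Martin oxidation runs without base, so the β-bromo aldehyde 2 should neither lose HBr nor enolise, and the TMSOTf-catalysed acetalisation with the bis-silylated glycol at −78 °C masks it at once, the stereocentre of 1 being carried through untouched.

Step 2
Reactants: 1 (S)-3-bromo-2-methylpropan-1-ol
Product: 4 (R)-2-methylbutan-1-ol
Conditions: MeMgBr (2.5 equiv), Li2CuCl4 (5 mol %), THF, −20 → 23 °C
Reagents that add atoms: methylmagnesium bromide, C[Mg]Br
Why: Copper-catalysed alkyl–alkyl Grignard cross-coupling replaces the primary bromide of the magnesium alkoxide of 1 by methyl without touching the neighbouring stereocentre, whose descriptor changes to R only because the priorities change.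

Step 3
Reactants: 4 (R)-2-methylbutan-1-ol
Product: 6 (R,E)-4-methylhex-2-enal, via (R)-2-methylbutanal 5 (not isolated)
Conditions: TEMPO (10 mol %), PhI(OAc)2, CH2Cl2, 23 °C; then Ph3P=CHCHO, 40 °C (sealed)
Reagents that add atoms: (triphenylphosphoranylidene)acetaldehyde, O=CC=P(c1ccccc1)(c1ccccc1)c1ccccc1
Why: Nitroxyl-catalysed alcohol oxidation and Wittig olefination with the stabilised formyl ylide in one flask spare the isolation of the volatile, epimerisable aldehyde 5, and the stabilised ylide should give the E-enal.

Step 4
Reactants: 6 (R,E)-4-methylhex-2-enal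
Product: 7 (1E,3E,5R)-1-iodo-5-methylhepta-1,3-diene
Conditions: CrCl2, CHI3, THF–dioxane, 0 °C
Reagents that add atoms: iodoform, IC(I)I
Why: Takai olefination with the geminal dichromium species from CHI3 and CrCl2 is non-basic, adds 1,2 to the enal and should give the E-alkenyl iodide by anti elimination, leaving the allylic stereocentre alone.

Step 5
Reactants: 3 (S)-2-(1-bromopropan-2-yl)-1,3-dioxolane; 7 (1E,3E,5R)-1-iodo-5-methylhepta-1,3-diene; 8 prop-2-yn-1-ol
Product: 12 (2Z,4E,6E,8R)-2-[(2R)-2-(1,3-dioxolan-2-yl)propyl]-8-methyldeca-2,4,6-trien-1-ol, via Grignard reagent 9 (not isolated), via chloromagnesium propargyl oxide 10 (not isolated), via oxamagnesole 11 (not isolated)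
Conditions: 3, Mg turnings, THF, 25 °C; 8, i-PrMgCl (1.0 equiv), THF, −20 °C; combine (9 in slight excess), CuI (10 mol %), −10 → 23 °C; then 7, Pd(PPh3)4 (5 mol %), 23 °C
Reagents that add atoms: none
Why: Under catalysis by monovalent copper, Grignard reagent 9 adds across the triple bond of alkoxide 10 with the alkyl group going to the inner alkyne carbon (future C5) and magnesium to the terminal carbon (future C1') in an anti sense, because the alkoxide oxygen holds the metal, which gives oxamagnesole 11; oxidative addition of 7 to zerovalent palladium, transmetalation of the C1'–Mg bond and reductive elimination then form the C1'–C2' bond with retention at both alkenyl carbons. The closest known reaction type is the copper-catalysed carbomagnesiation of prop-2-yn-1-ol, whose chelate gives Z-3-iodo-2-alkylallyl alcohols with iodine, run in one flask with a Kumada–Corriu coupling of the alkenylmagnesium chelate with alkenyl halides, a three-component sequence already shown for propargylic alcohols. No ring of 12 is closed; the temporary five-membered ring of 11 closes when magnesium is bound by both O1 and C1' in the anti addition, and it is opened again by transmetalation and work-up. No sp3 stereocentre is formed; the Z geometry of C5=C1' is dictated by the chelate ring, in which C1' and C6 must be cis, while C3, C6' and the E,E-diene are carried in unchanged. The step needs regioselectivity (alkyl to C5), which the alkoxide direction secures, and chemoselectivity in the coupling (alkenyl before alkyl magnesium), which the small excess of 9 and the faster transmetalation of the sp2 carbon secure; the dioxolane is inert to all reagents present.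

Step 6
Reactants: 12 (2Z,4E,6E,8R)-2-[(2R)-2-(1,3-dioxolan-2-yl)propyl]-8-methyldeca-2,4,6-trien-1-ol
Product: 13 (3R,5Z)-3-methyl-5-[(2E,4E,6R)-6-methylocta-2,4-dien-1-ylidene]oxan-2-ol
Conditions: PPTS (cat.), acetone–H2O, 40 °C
Reagents that add atoms: water, O
Why: Mild acid-catalysed acetal hydrolysis is helped by the C6 hydroxyl, which captures the oxocarbenium ion or the liberated aldehyde as the six-membered lactol, and PPTS should be too weak an acid to ionise the trienyl carbinol or to enolise at C3.

Step 7
Reactants: 14 5-bromo-2,4-dichloropyridine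
Product: 15 2,4-bis(benzyloxy)-5-bromopyridine
Conditions: BnOH, NaH, THF–DMF, 0 → 80 °C
Reagents that add atoms: benzyl alcohol, OCc1ccccc1
Why: Twofold nucleophilic aromatic substitution takes place at the chlorides in positions 4 and 2, which are activated by the ring nitrogen, while the bromide in position 5 is not activated and stays for the next step.

Step 8
Reactants: 15 2,4-bis(benzyloxy)-5-bromopyridine
Product: 16 2,4-bis(benzyloxy)-5-phenylpyridine
Conditions: PhB(OH)2, Pd(PPh3)4 (3 mol %), Na2CO3, dioxane–H2O, 90 °C
Reagents that add atoms: phenylboronic acid, OB(O)c1ccccc1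
Why: Suzuki–Miyaura coupling of the only carbon–halogen bond left installs the 5-phenyl group under conditions that benzyl ethers tolerate.

Step 9
Reactants: 16 2,4-bis(benzyloxy)-5-phenylpyridine
Product: 17 2,4-bis(benzyloxy)-5-phenylpyridine 1-oxide
Conditions: mCPBA, CH2Cl2, 0 → 23 °C
Reagents that add atoms: 3-chloroperbenzoic acid, OOC(=O)c1cccc(Cl)c1
Why: Peracid N-oxidation of the electron-rich dialkoxypyridine brings in the N–O oxygen before any alkene is present in this fragment.

Step 10
Reactants: 17 2,4-bis(benzyloxy)-5-phenylpyridine 1-oxide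
Product: 18 1,4-dihydroxy-5-phenylpyridin-2(1H)-one
Conditions: H2 (1 atm), Pd/C (10 wt % palladium on carbon), EtOAc–MeOH, 23 °C
Reagents that add atoms: none
Why: Hydrogenolysis removes both O-benzyl groups, and the 2-hydroxypyridine N-oxide set free tautomerises to the N-hydroxy-2-pyridone, whose N–O bond is reduced much more slowly, so that the uptake is stopped after two equivalents of H2.

Step 11
Reactants: 13 (3R,5Z)-3-methyl-5-[(2E,4E,6R)-6-methylocta-2,4-dien-1-ylidene]oxan-2-ol; 18 1,4-dihydroxy-5-phenylpyridin-2(1H)-one
Product: 20 1,4-dihydroxy-3-{(2R,3R,5Z)-3-methyl-5-[(2E,4E,6R)-6-methylocta-2,4-dien-1-ylidene]oxan-2-yl}-5-phenylpyridin-2(1H)-one, via pyridone methide 19 (not isolated)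
Conditions: Et3N (cat.), EtOH, 50 °C
Reagents that add atoms: none
Why: Ring-chain tautomerism of 13 exposes the aldehyde for a Knoevenagel condensation at the nucleophilic C3 of 18, and the exocyclic carbon of the resulting pyridone methide 19 is captured by the C6 hydroxyl in a reversible 6-exo-trig oxa-Michael addition, so that C2 is set under thermodynamic control with the pyridone equatorial and trans to the C3 methyl group (2R).

## Compound list

1 | (S)-3-bromo-2-methylpropan-1-ol | OC[C@H](C)CBr | starting material
2 | (S)-3-bromo-2-methylpropanal | O=C[C@H](C)CBr | intermediate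
3 | (S)-2-(1-bromopropan-2-yl)-1,3-dioxolane | O1CCOC1[C@H](C)CBr | intermediate
4 | (R)-2-methylbutan-1-ol | CC[C@@H](C)CO | intermediate
5 | (R)-2-methylbutanal | CC[C@@H](C)C=O | intermediate
6 | (R,E)-4-methylhex-2-enal | CC[C@@H](C)/C=C/C=O | intermediate
7 | (1E,3E,5R)-1-iodo-5-methylhepta-1,3-diene | CC[C@@H](C)/C=C/C=C/I | intermediate
8 | prop-2-yn-1-ol | C#CCO | starting material
9 | [(S)-2-(1,3-dioxolan-2-yl)propyl]magnesium bromide | Br[Mg]C[C@@H](C)C1OCCO1 | intermediate
10 | chloromagnesium prop-2-yn-1-olate | C#CCO[Mg]Cl | intermediate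
11 | 4-[(2R)-2-(1,3-dioxolan-2-yl)propyl]-2,5-dihydro-1,2-oxamagnesole | C[C@H](CC1=C[Mg]OC1)C1OCCO1 | intermediate
12 | (2Z,4E,6E,8R)-2-[(2R)-2-(1,3-dioxolan-2-yl)propyl]-8-methyldeca-2,4,6-trien-1-ol | CC[C@@H](C)/C=C/C=C/C=C(\CO)C[C@@H](C)C1OCCO1 | intermediate
13 | (3R,5Z)-3-methyl-5-[(2E,4E,6R)-6-methylocta-2,4-dien-1-ylidene]oxan-2-ol (C2 epimers) | CC[C@@H](C)/C=C/C=C/C=C1\COC(O)[C@H](C)C1 | intermediate
14 | 5-bromo-2,4-dichloropyridine | Clc1cc(Cl)c(Br)cn1 | starting material
15 | 2,4-bis(benzyloxy)-5-bromopyridine | Brc1cnc(OCc2ccccc2)cc1OCc1ccccc1 | intermediate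
16 | 2,4-bis(benzyloxy)-5-phenylpyridine | c1ccccc1-c1cnc(OCc2ccccc2)cc1OCc1ccccc1 | intermediate
17 | 2,4-bis(benzyloxy)-5-phenylpyridine 1-oxide | [O-][n+]1cc(-c2ccccc2)c(OCc2ccccc2)cc1OCc1ccccc1 | intermediate
18 | 1,4-dihydroxy-5-phenylpyridin-2(1H)-one | O=c1cc(O)c(-c2ccccc2)cn1O | intermediate
19 | 1-hydroxy-3-[(2R,4Z,6E,8E,10R)-4-(hydroxymethyl)-2,10-dimethyldodeca-4,6,8-trien-1-ylidene]-5-phenylpyridine-2,4(1H,3H)-dione | CC[C@@H](C)/C=C/C=C/C=C(\CO)C[C@@H](C)C=C1C(=O)C(-c2ccccc2)=CN(O)C1=O | intermediate
20 | 1,4-dihydroxy-3-{(2R,3R,5Z)-3-methyl-5-[(2E,4E,6R)-6-methylocta-2,4-dien-1-ylidene]oxan-2-yl}-5-phenylpyridin-2(1H)-one | CC[C@@H](C)/C=C/C=C/C=C1\CO[C@@H](c2c(O)c(-c3ccccc3)cn(O)c2=O)[C@H](C)C1 | target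

## Step count and risks

Total step count: 11. Longest linear sequence: 6 steps (steps 2, 3, 4, 5, 6 and 11).

**Step 5.**
- What may go wrong: the β-branched Grignard reagent may add slowly. The alkenylmagnesium may then be protonated by the acidic alkyne C–H of unconsumed alkoxide. Left-over alkylmagnesium may be coupled to the dienyl iodide in place of the alkenylmagnesium.
- Fallback: it sets out from 11 (made from 3 and 8 as in step 5) and from 7, and it comes back at 12. The two events are separated and the polarity of the partners is inverted.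
- Compound 11 is quenched with iodine to give (2Z)-2-[(2R)-2-(1,3-dioxolan-2-yl)propyl]-3-iodoprop-2-en-1-ol F1, which can be purified.
- Compound 7 is turned by Miyaura borylation (B2pin2, PdCl2(PPh3)2, PPh3, KOPh, toluene, 50 °C) into 2-[(1E,3E,5R)-5-methylhepta-1,3-dien-1-yl]-4,4,5,5-tetramethyl-1,3,2-dioxaborolane F2.
- A Suzuki–Miyaura coupling of the two (Pd(PPh3)4, aqueous NaOH, THF, 23 °C) forms the same C1'–C2' bond with retention at both carbons.

**Step 11.**
- What may go wrong: C3 may epimerise through enolisation of the open aldehyde or through tautomerisation of the pyridone methide to its dienol. The methide may be captured by a second pyridone. It may also undergo an intramolecular hetero-Diels–Alder reaction with the C5=C1' alkene.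
- Fallback: it sets out from 13 and 18 and comes back at 20. It replaces the methide pathway by a Friedel–Crafts-type C-glycosylation through the ring oxocarbenium ion.
- Compound 13 is acetylated (Ac2O, pyridine) to (3R,5Z)-3-methyl-5-[(2E,4E,6R)-6-methylocta-2,4-dien-1-ylidene]oxan-2-yl acetate F3.
- Compound 18 is silylated (N,O-bis(trimethylsilyl)acetamide, CH2Cl2) to 5-phenyl-1,4-bis(trimethylsilyloxy)pyridin-2(1H)-one F4.
- The two are joined with TMSOTf in CH2Cl2 at −78 °C, with attack anti to the C3 methyl group. Aqueous work-up removes the silyl groups.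

**Step 6.**
- What may go wrong: acid may ionise the trienyl carbinol, with allylic transposition and loss of the Z geometry. The reaction may also stall at the mixed hydroxyethyl acetal.
- Fallback: it sets out from 12 and comes back at 13, and it avoids Brønsted acid.
- TESOTf and 2,6-lutidine (CH2Cl2, 0 °C, then water) cleave the dioxolane through its lutidinium salt under weakly basic conditions and silylate the C6 hydroxyl. This gives (2R,4Z,6E,8E,10R)-2,10-dimethyl-4-[(triethylsilyloxy)methyl]dodeca-4,6,8-trienal F5.
- Buffered HF·pyridine (THF, 0 °C) then frees the hydroxyl, which closes to the lactol.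

## Further compounds

F1 | step 5 | (2Z)-2-[(2R)-2-(1,3-dioxolan-2-yl)propyl]-3-iodoprop-2-en-1-ol | I/C=C(\CO)C[C@@H](C)C1OCCO1
F2 | step 5 | 2-[(1E,3E,5R)-5-methylhepta-1,3-dien-1-yl]-4,4,5,5-tetramethyl-1,3,2-dioxaborolane | CC[C@@H](C)/C=C/C=C/B1OC(C)(C)C(C)(C)O1
F3 | step 11 | (3R,5Z)-3-methyl-5-[(2E,4E,6R)-6-methylocta-2,4-dien-1-ylidene]oxan-2-yl acetate | CC[C@@H](C)/C=C/C=C/C=C1\COC(OC(C)=O)[C@H](C)C1
F4 | step 11 | 5-phenyl-1,4-bis(trimethylsilyloxy)pyridin-2(1H)-one | C[Si](C)(C)Oc1cc(=O)n(O[Si](C)(C)C)cc1-c1ccccc1
F5 | step 6 | (2R,4Z,6E,8E,10R)-2,10-dimethyl-4-[(triethylsilyloxy)methyl]dodeca-4,6,8-trienal | CC[C@@H](C)/C=C/C=C/C=C(\CO[Si](CC)(CC)CC)C[C@@H](C)C=O
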